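**Retrosynthetic overview**

1. The target is a 2-aryl-3-hydroxymethyl-4-benzyl oxolane (ring C). The route rests on one feature: the only free phenol O–H is on the guaiacyl ring (ring A), para to the ring carbon bonded to C2 of ring C. C2 can therefore be the exocyclic carbon of a p-quinone methide of ring A, which the fully methylated veratryl ring (ring B) cannot form.
2. Last disconnection, O1–C2: anodic dehydrogenation of the phenolic dibenzylbutanediol gives that quinone methide, and the hydroxymethyl oxygen of the ring B half closes ring C. Ring C is the only ring formed that stays in the target, and it is formed last.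
3. The (2R,3R)-diol comes from the trans-(3R,4R)-dibenzylbutyrolactone by LiAlH4 reduction and O-debenzylation. That lactone comes from trans-alkylation of (R)-4-(3,4-dimethoxybenzyl)oxolan-2-one with 4-benzyloxy-3-methoxybenzyl bromide.
4. The (R)-lactone comes from an Evans alkylation of the N-(3-arylpropanoyl) derivative of (S)-4-benzyl-2-oxazolidinone with tert-butyl bromoacetate, LiBH4 reduction and lactonisation. This auxiliary-set centre relays to the other two.

Key step: step 9

Remark: 4-benzyloxy-3-methoxybenzyl alcohol (10) is assumed to be commercial; it is otherwise one NaBH4 reduction away from O-benzylvanillin. Ring A = 4-hydroxy-3-methoxyphenyl, ring B = 3,4-dimethoxyphenyl, ring C = oxolane.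

**Route**

Step 1
Reactants: 1 3-(3,4-dimethoxyphenyl)propanoic acid; 2 (S)-4-benzyl-2-oxazolidinone
Product: 4 (4S)-4-benzyl-3-[3-(3,4-dimethoxyphenyl)propanoyl]oxazolidin-2-one, via mixed pivalic anhydride 3 (not isolated)
Conditions: PivCl, Et3N, THF, −20 °C; then LiCl, 2, −20 °C to rt
Reagents that add atoms: none
Why: N-acylation of the oxazolidinone by acyl transfer from the mixed pivalic anhydride (LiCl/Et3N-promoted) should occur at the unhindered arylpropanoyl carbonyl and creates no stereocentre.

Step 2
Reactants: 4 (4S)-4-benzyl-3-[3-(3,4-dimethoxyphenyl)propanoyl]oxazolidin-2-one; 5 tert-butyl bromoacetate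
Product: 7 tert-butyl (3R)-4-[(4S)-4-benzyl-2-oxooxazolidin-3-yl]-3-(3,4-dimethoxybenzyl)-4-oxobutanoate, via sodium Z-enolate 6 (not isolated)
Conditions: NaN(SiMe3)2, THF, −78 °C; then 5, −78 to −40 °C
Reagents that add atoms: none
Why: Evans asymmetric alkylation: the chelated sodium Z-enolate is shielded on one face by the C4 benzyl group of the auxiliary, so the reactive α-bromo ester should add to the opposite face and set the new centre as R.

Step 3
Reactants: 7 tert-butyl (3R)-4-[(4S)-4-benzyl-2-oxooxazolidin-3-yl]-3-(3,4-dimethoxybenzyl)-4-oxobutanoate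
Product: 8 tert-butyl (3R)-3-(3,4-dimethoxybenzyl)-4-hydroxybutanoate
Conditions: LiBH4, MeOH (1 equiv), THF, 0 °C
Reagents that add atoms: none
Why: Reductive removal of the auxiliary with LiBH4 relies on the exocyclic imide carbonyl being far more electrophilic than the hindered tert-butyl ester, and the stereocentre is carried through unchanged.

Step 4
Reactants: 8 tert-butyl (3R)-3-(3,4-dimethoxybenzyl)-4-hydroxybutanoate
Product: 9 (4R)-4-(3,4-dimethoxybenzyl)oxolan-2-one
Conditions: TsOH·H2O (cat.), toluene, 80 °C
Reagents that add atoms: none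
Why: Acid-catalysed lactonisation (intramolecular transesterification of the γ-hydroxy tert-butyl ester) should close the five-membered lactone without touching the stereocentre.

Step 5
Reactants: 10 4-benzyloxy-3-methoxybenzyl alcohol
Product: 11 4-benzyloxy-3-methoxybenzyl bromide
Conditions: PBr3, CH2Cl2, 0 °C
Reagents that add atoms: phosphorus tribromide, BrP(Br)Br
Why: Bromination of an electron-rich benzylic alcohol with PBr3 (substitution via the phosphite ester) is fast at 0 °C and leaves the benzyl aryl ether intact; the bromide is used without storage.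

Step 6
Reactants: 9 (4R)-4-(3,4-dimethoxybenzyl)oxolan-2-one; 11 4-benzyloxy-3-methoxybenzyl bromide
Product: 13 (3R,4R)-3-(4-benzyloxy-3-methoxybenzyl)-4-(3,4-dimethoxybenzyl)oxolan-2-one, via lithium lactone enolate 12 (not isolated)
Conditions: LiN(SiMe3)2, THF, −78 °C; then 11, DMPU, −78 to −30 °C
Reagents that add atoms: none
Why: Diastereoselective alkylation of a γ-butyrolactone lithium enolate: the benzylic bromide should approach the enolate face anti to the C4 substituent, which sets C3 as R and gives the 3,4-trans lactone.

Step 7
Reactants: 13 (3R,4R)-3-(4-benzyloxy-3-methoxybenzyl)-4-(3,4-dimethoxybenzyl)oxolan-2-one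
Product: 14 (2R,3R)-2-(4-benzyloxy-3-methoxybenzyl)-3-(3,4-dimethoxybenzyl)butane-1,4-diol
Conditions: LiAlH4, THF, 0 °C to rt; H2O/NaOH work-up
Reagents that add atoms: none
Why: Hydride reduction of the lactone with LiAlH4 gives the 1,4-diol; addition to the carbonyl is faster than enolisation, so both stereocentres should be retained.

Step 8
Reactants: 14 (2R,3R)-2-(4-benzyloxy-3-methoxybenzyl)-3-(3,4-dimethoxybenzyl)butane-1,4-diol
Product: 15 (2R,3R)-2-(3,4-dimethoxybenzyl)-3-(4-hydroxy-3-methoxybenzyl)butane-1,4-diol
Conditions: H2 (1 atm), Pd/C, EtOAc/MeOH, rt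
Reagents that add atoms: none
Why: Catalytic hydrogenolysis of the benzyl aryl ether over Pd/C frees the phenol; the molecule has no other benzylic C–O bond, and the arenes and primary alcohols are inert under these conditions.

Step 9
Reactants: 15 (2R,3R)-2-(3,4-dimethoxybenzyl)-3-(4-hydroxy-3-methoxybenzyl)butane-1,4-diol
Product: 17 4'-O-methyllariciresinol ([(2S,3R,4R)-4-(3,4-dimethoxybenzyl)-2-(4-hydroxy-3-methoxyphenyl)oxolan-3-yl]methanol), via p-quinone methide 16 (not isolated)
Conditions: graphite anode, Pt cathode, undivided cell, constant current (about 1 mA cm−2, anode kept near the first oxidation wave of 15), 2.0 F mol−1; 2,6-lutidine (10 equiv), nBu4NBF4 (0.1 M), MeCN/CH2Cl2 (4:1), 5 mM in 15, 0 °C, argon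
Reagents that add atoms: none
Why: In the lutidine-buffered medium the phenol of ring A loses two electrons and its O–H proton, the oxidised ring gives up the para-benzylic proton to 2,6-lutidine to become p-quinone methide 16, and the lutidinium formed is reduced to H2 at the cathode. The closest known reaction type is the two-electron oxidation of 4-alkyl-2-methoxyphenols (at an anode, or with DDQ or Ag2O) to p-quinone methides that are trapped by a pendant alcohol. Ring C closes by 5-exo-trig conjugate addition of the hydroxymethyl oxygen of the ring B half to the methide carbon, which rearomatises ring A, whereas the hydroxymethyl group on the neighbouring carbon could reach the methide carbon only by forming an oxetane. The new C2 centre is controlled by the existing C3 centre: the aryl group should take the face anti to the C3 hydroxymethyl group in the methide conformer of least allylic strain, and the 2,3-trans ether is also the more stable product should the addition be reversible. The step needs oxidation of ring A and not ring B, which the single free phenol secures because with base it is oxidised well below a dimethoxyarene. It also needs oxygen and not carbon attack on the methide: the non-acidic buffer leaves the methide unprotonated so that ring B should not add to give the aryltetralin, and the charge limit of two electrons per molecule guards against further oxidation of the product phenol.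

**Compound list**

1 | 3-(3,4-dimethoxyphenyl)propanoic acid | COc1ccc(CCC(=O)O)cc1OC | starting material
2 | (S)-4-benzyl-2-oxazolidinone | O=C1N[C@@H](Cc2ccccc2)CO1 | starting material
3 | 3-(3,4-dimethoxyphenyl)propanoic pivalic anhydride | COc1ccc(CCC(=O)OC(=O)C(C)(C)C)cc1OC | intermediate
4 | (4S)-4-benzyl-3-[3-(3,4-dimethoxyphenyl)propanoyl]oxazolidin-2-one | COc1ccc(CCC(=O)N2[C@@H](Cc3ccccc3)COC2=O)cc1OC | intermediate
5 | tert-butyl bromoacetate | CC(C)(C)OC(=O)CBr | starting material
6 | sodium Z-enolate of 4 | COc1ccc(C/C=C(\[O-])N2[C@@H](Cc3ccccc3)COC2=O)cc1OC.[Na+] | intermediate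
7 | tert-butyl (3R)-4-[(4S)-4-benzyl-2-oxooxazolidin-3-yl]-3-(3,4-dimethoxybenzyl)-4-oxobutanoate | CC(C)(C)OC(=O)C[C@@H](Cc1ccc(OC)c(OC)c1)C(=O)N1[C@@H](Cc2ccccc2)COC1=O | intermediate
8 | tert-butyl (3R)-3-(3,4-dimethoxybenzyl)-4-hydroxybutanoate | CC(C)(C)OC(=O)C[C@@H](Cc1ccc(OC)c(OC)c1)CO | intermediate
9 | (4R)-4-(3,4-dimethoxybenzyl)oxolan-2-one | O=C1C[C@@H](Cc2ccc(OC)c(OC)c2)CO1 | intermediate
10 | 4-benzyloxy-3-methoxybenzyl alcohol | COc1cc(CO)ccc1OCc1ccccc1 | starting material
11 | 4-benzyloxy-3-methoxybenzyl bromide | COc1cc(CBr)ccc1OCc1ccccc1 | intermediate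
12 | lithium enolate of 9 | [Li+].[O-]C1=C[C@@H](Cc2ccc(OC)c(OC)c2)CO1 | intermediate
13 | (3R,4R)-3-(4-benzyloxy-3-methoxybenzyl)-4-(3,4-dimethoxybenzyl)oxolan-2-one (O-benzylarctigenin) | O=C1OC[C@H](Cc2ccc(OC)c(OC)c2)[C@H]1Cc1ccc(OCc2ccccc2)c(OC)c1 | intermediate
14 | (2R,3R)-2-(4-benzyloxy-3-methoxybenzyl)-3-(3,4-dimethoxybenzyl)butane-1,4-diol | COc1cc(C[C@@H](CO)[C@H](CO)Cc2ccc(OC)c(OC)c2)ccc1OCc1ccccc1 | intermediate
15 | (2R,3R)-2-(3,4-dimethoxybenzyl)-3-(4-hydroxy-3-methoxybenzyl)butane-1,4-diol | COc1cc(C[C@@H](CO)[C@H](CO)Cc2ccc(OC)c(OC)c2)ccc1O | intermediate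
16 | 4-[(2R,3R)-3-(3,4-dimethoxybenzyl)-4-hydroxy-2-(hydroxymethyl)butylidene]-2-methoxycyclohexa-2,5-dien-1-one (p-quinone methide, exocyclic C=C geometry not defined) | COC1=CC(=C[C@@H](CO)[C@H](CO)Cc2ccc(OC)c(OC)c2)C=CC1=O | intermediate
17 | 4'-O-methyllariciresinol, [(2S,3R,4R)-4-(3,4-dimethoxybenzyl)-2-(4-hydroxy-3-methoxyphenyl)oxolan-3-yl]methanol | COc1cc([C@H]2OC[C@H](Cc3ccc(OC)c(OC)c3)[C@@H]2CO)ccc1O | target

**Step count**

Total steps: 9. Longest linear sequence: 8 steps (steps 1–4 and 6–9, from acid 1 to target 17); step 5 is a one-step side branch.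

**Steps most likely to fail**

Step 9. Several processes may compete with formation and 5-exo closure of the methide:
- Attack of the nearer hydroxymethyl oxygen on the ring A carbon para to the phenol before the benzylic proton is lost (dearomatising spiro-etherification).
- Coupling of phenoxyl radicals through the free position ortho to the phenol.
- Carbon attack of ring B on the methide (aryltetralin closure) if the medium turns acidic.
- Further oxidation of the product phenol at C2.
- Incomplete facial selectivity at C2.

The fallback puts the C2 oxygen in by C–C bond formation instead of C–H oxidation; it sets out from lactone 9 and returns at target 17. Lithium enolate 12 is added at −78 °C to 4-benzyloxy-3-methoxybenzaldehyde (COc1cc(C=O)ccc1OCc1ccccc1) in an aldol addition anti to the C4 substituent. This should give the aldol adduct F1 as a mixture of carbinol epimers. LiAlH4 in THF reduces it to the triol F2. Catalytic camphorsulfonic acid in CH2Cl2 at 0 °C ionises the benzylic alcohol, the cation being stabilised by the para benzyloxy group. The hydroxymethyl group of the ring B half then closes the oxolane to the 2,3-trans ether, the O-benzyl ether of the target F3, with both carbinol epimers converging. A brief hydrogenolysis (H2, Pd/C, EtOAc), monitored so that the benzylic C2–O bond of the oxolane is not cleaved, frees the phenol to give 17.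

Step 6. The alkylation may suffer from proton exchange between product and enolate followed by a second alkylation, from decomposition of the electron-rich benzylic bromide if the alkylation is slow, and from erosion of the trans selectivity. The fallback sets out from lactone 9 and returns at diol 15. Aldol addition of enolate 12 to 4-benzyloxy-3-methoxybenzaldehyde gives the aldol adduct F1 as described above; the aldolate is not enolised further, so over-reaction is not possible. Hydrogenolysis over Pd/C in AcOH with a trace of HClO4 removes the benzylic hydroxyl and the O-benzyl group in one operation and should give (−)-arctigenin F4 with the trans relation intact. LiAlH4 in excess, to allow for the phenoxide, then gives 15.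

Step 3. Hydride may attack the ring carbonyl of the oxazolidinone (endocyclic cleavage), and the lithium alkoxide may lactonise early, after which the lactone is over-reduced to a diol. The fallback sets out from imide 7 and returns at hydroxy ester 8. LiOH/H2O2 (THF/H2O, 0 °C) cleaves the auxiliary hydrolytically to the succinic half-ester acid F5. BH3·SMe2 (THF, 0 °C) then reduces the free carboxylic acid in the presence of the tert-butyl ester to give 8.

**Further compounds**

F1 | step 9 | (3S,4R)-3-[(4-benzyloxy-3-methoxyphenyl)(hydroxy)methyl]-4-(3,4-dimethoxybenzyl)oxolan-2-one, both carbinol epimers | O=C1OC[C@H](Cc2ccc(OC)c(OC)c2)[C@H]1C(O)c1ccc(OCc2ccccc2)c(OC)c1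
F2 | step 9 | (2R,3R)-2-[(4-benzyloxy-3-methoxyphenyl)(hydroxy)methyl]-3-(3,4-dimethoxybenzyl)butane-1,4-diol, both carbinol epimers | COc1cc(C(O)[C@@H](CO)[C@H](CO)Cc2ccc(OC)c(OC)c2)ccc1OCc1ccccc1
F3 | step 9 | [(2S,3R,4R)-2-(4-benzyloxy-3-methoxyphenyl)-4-(3,4-dimethoxybenzyl)oxolan-3-yl]methanol | COc1cc([C@H]2OC[C@H](Cc3ccc(OC)c(OC)c3)[C@@H]2CO)ccc1OCc1ccccc1
F4 | step 6 | (−)-arctigenin, (3R,4R)-4-(3,4-dimethoxybenzyl)-3-(4-hydroxy-3-methoxybenzyl)oxolan-2-one | O=C1OC[C@H](Cc2ccc(OC)c(OC)c2)[C@H]1Cc1ccc(O)c(OC)c1
F5 | step 3 | (2R)-4-tert-butoxy-2-(3,4-dimethoxybenzyl)-4-oxobutanoic acid | CC(C)(C)OC(=O)C[C@@H](Cc1ccc(OC)c(OC)c1)C(=O)O
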